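**Retrosynthetic overview**
- The target is a 2,4-cis (2S,4S) 4-aryl-flavan. The last step is hydrogenation of a penta-O-benzyl 4-aryl-2H-chromene, which sets C4 cis to the C2 aryl and removes all five benzyl groups.
- Key disconnection: the C4–aryl bond. The flavanone C4 carbonyl carbon is turned, through its N-tosylhydrazone, into a nucleophilic diazo/palladium-carbene carbon (an alkenyl-anion equivalent of the ketone) and joined to the bromide-bearing carbon of the acylphloroglucinol ring. Both carbons are natively electrophilic.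
- The (2S)-flavanone comes from 7-(benzyloxy)chromone by enantioselective conjugate addition of an arylboronic acid, which sets C2.
- The aryl bromide comes from phloroglucinol by C-acylation with 9-phenylnonanoic acid, tri-O-benzylation and ring bromination.
- Ring order: only the pyranone ring is built (chromone, step 1). Ring A, ring B and the phloroglucinol ring are bought as aromatic rings.

Assumption: 9-phenylnonanoic acid, 4'-benzyloxy-2'-hydroxyacetophenone and 4-(benzyloxy)phenylboronic acid are taken as catalogue chemicals.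

**Step 1**
Reactants: 1 1-[4-(benzyloxy)-2-hydroxyphenyl]ethan-1-one
Product: 3 7-(benzyloxy)-4H-chromen-4-one, via enaminone 2 (not isolated)
Conditions: DMF-DMA (1.5 equiv), toluene, 100 °C; then conc. HCl, CH2Cl2, 40 °C
Reagents that add atoms: N,N-dimethylformamide dimethyl acetal, COC(OC)N(C)C
Why: Enaminone formation at the methyl ketone followed by acid-promoted intramolecular oxa-Michael addition–elimination of dimethylamine is the standard enaminone route to chromones; no stereocentre is formed.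

**Step 2**
Reactants: 3 7-(benzyloxy)-4H-chromen-4-one; 4 [4-(benzyloxy)phenyl]boronic acid
Product: 5 (2S)-7-(benzyloxy)-2-[4-(benzyloxy)phenyl]-2,3-dihydro-4H-chromen-4-one
Conditions: Pd(OCOCF3)2 (5 mol %), (R)-t-BuPyOx (6 mol %), NH4PF6 (30 mol %), H2O (5 equiv), 4 (2 equiv), ClCH2CH2Cl, 60 °C; recrystallise
Reagents that add atoms: none
Why: Stoltz-type asymmetric conjugate addition, in which a cationic aryl–palladium PyOx complex (divalent palladium throughout) delivers the aryl group to C2 on the face fixed by the ligand and water protonates the palladium enolate; the (S)-ligand is expected, by analogy with its cyclic-enone additions, to give 2R flavanones, so the (R)-ligand is used for 2S (to be confirmed by chiral HPLC), and the near-neutral conditions avoid retro-oxa-Michael racemisation.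

**Step 3**
Reactants: 6 benzene-1,3,5-triol (phloroglucinol); 7 9-phenylnonanoic acid
Product: 8 9-phenyl-1-(2,4,6-trihydroxyphenyl)nonan-1-one
Conditions: BF3·OEt2 (neat), 90 °C, 2 h; aqueous NaOAc work-up
Reagents that add atoms: none
Why: BF3-promoted Friedel–Crafts C-acylation of phloroglucinol by the free acid stops at the mono-ketone because the chelated acyl group deactivates the ring.

**Step 4**
Reactants: 8 9-phenyl-1-(2,4,6-trihydroxyphenyl)nonan-1-one
Product: 9 9-phenyl-1-[2,4,6-tris(benzyloxy)phenyl]nonan-1-one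
Conditions: BnBr (3.6 equiv), K2CO3 (4.5 equiv), DMF, 70 °C
Reagents that add atoms: benzyl bromide, BrCc1ccccc1
Why: Williamson etherification in a polar aprotic solvent favours O- over C-benzylation, and heating drives the two chelated ortho hydroxyls to react as well.

**Step 5**
Reactants: 9 9-phenyl-1-[2,4,6-tris(benzyloxy)phenyl]nonan-1-one
Product: 10 1-[3-bromo-2,4,6-tris(benzyloxy)phenyl]-9-phenylnonan-1-one
Conditions: NBS (1.0 equiv), CH2Cl2, 0 °C, dark
Reagents that add atoms: N-bromosuccinimide, O=C1CCC(=O)N1Br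
Why: Electrophilic aromatic bromination at one of the two equivalent free positions of the trialkoxy ring is far faster than ketone α-bromination, and one equivalent at 0 °C limits dibromination.

**Step 6 (key step)**
Reactants: 5 (2S)-7-(benzyloxy)-2-[4-(benzyloxy)phenyl]-2,3-dihydro-4H-chromen-4-one; 11 4-methylbenzenesulfonohydrazide; 10 1-[3-bromo-2,4,6-tris(benzyloxy)phenyl]-9-phenylnonan-1-one
Product: 14 1-{2,4,6-tris(benzyloxy)-3-[(2S)-7-(benzyloxy)-2-[4-(benzyloxy)phenyl]-2H-chromen-4-yl]phenyl}-9-phenylnonan-1-one, via N-tosylhydrazone 12 (not isolated), via 4-diazochromane 13 (not isolated)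
Conditions: 11 (1.05 equiv), 1,4-dioxane, 4 Å MS, 80 °C; then 10 (1.0 equiv), Pd2(dba)3 (2.5 mol %), XPhos (10 mol %), LiOtBu (3 equiv), 100 °C
Reagents that add atoms: none
Why: Barluenga cross-coupling, in which base converts hydrazone 12 into diazo compound 13 (Bamford–Stevens), the aryl–palladium bromide formed from 10 and zerovalent palladium/XPhos captures it as a palladium carbene, aryl migration onto the carbene carbon forges the C4–aryl bond with the former carbonyl carbon acting as the nucleophilic partner, and β-hydride elimination (possible only toward C3) gives the 2H-chromene with the C2 stereocentre untouched.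

**Step 7**
Reactants: 14 1-{2,4,6-tris(benzyloxy)-3-[(2S)-7-(benzyloxy)-2-[4-(benzyloxy)phenyl]-2H-chromen-4-yl]phenyl}-9-phenylnonan-1-one
Product: 15 1-{2,4,6-trihydroxy-3-[(2S,4S)-7-hydroxy-2-(4-hydroxyphenyl)-3,4-dihydro-2H-chromen-4-yl]phenyl}-9-phenylnonan-1-one
Conditions: H2 (1 atm), 10% Pd/C, EtOAc–MeOH 1:1, rt
Reagents that add atoms: none
Why: Heterogeneous syn-hydrogenation delivers hydrogen to the C3=C4 face opposite the C2 aryl group, so the new C4–H is trans to that aryl and the two aryl groups end up cis (4S from 2S), while the same catalyst hydrogenolyses all five benzyl ethers and leaves the chelated aryl ketone and the flavan C–O bond intact under these mild conditions.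

**Compound list**
1 | 1-[4-(benzyloxy)-2-hydroxyphenyl]ethan-1-one | CC(=O)c1ccc(OCc2ccccc2)cc1O | starting material
2 | (E)-1-[4-(benzyloxy)-2-hydroxyphenyl]-3-(dimethylamino)prop-2-en-1-one | CN(C)/C=C/C(=O)c1ccc(OCc2ccccc2)cc1O | intermediate
3 | 7-(benzyloxy)-4H-chromen-4-one | O=c1ccoc2cc(OCc3ccccc3)ccc12 | intermediate
4 | [4-(benzyloxy)phenyl]boronic acid | OB(O)c1ccc(OCc2ccccc2)cc1 | starting material
5 | (2S)-7-(benzyloxy)-2-[4-(benzyloxy)phenyl]-2,3-dihydro-4H-chromen-4-one | O=C1C[C@@H](c2ccc(OCc3ccccc3)cc2)Oc2cc(OCc3ccccc3)ccc12 | intermediate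
6 | benzene-1,3,5-triol (phloroglucinol) | Oc1cc(O)cc(O)c1 | starting material
7 | 9-phenylnonanoic acid | OC(=O)CCCCCCCCc1ccccc1 | starting material
8 | 9-phenyl-1-(2,4,6-trihydroxyphenyl)nonan-1-one | O=C(CCCCCCCCc1ccccc1)c1c(O)cc(O)cc1O | intermediate
9 | 9-phenyl-1-[2,4,6-tris(benzyloxy)phenyl]nonan-1-one | O=C(CCCCCCCCc1ccccc1)c1c(OCc2ccccc2)cc(OCc2ccccc2)cc1OCc1ccccc1 | intermediate
10 | 1-[3-bromo-2,4,6-tris(benzyloxy)phenyl]-9-phenylnonan-1-one | O=C(CCCCCCCCc1ccccc1)c1c(OCc2ccccc2)cc(OCc2ccccc2)c(Br)c1OCc1ccccc1 | intermediate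
11 | 4-methylbenzenesulfonohydrazide | Cc1ccc(cc1)S(=O)(=O)NN | starting material
12 | N'-[(2S)-7-(benzyloxy)-2-[4-(benzyloxy)phenyl]-2,3-dihydro-4H-chromen-4-ylidene]-4-methylbenzenesulfonohydrazide | Cc1ccc(cc1)S(=O)(=O)NN=C1C[C@@H](c2ccc(OCc3ccccc3)cc2)Oc2cc(OCc3ccccc3)ccc12 | intermediate
13 | (2S)-7-(benzyloxy)-2-[4-(benzyloxy)phenyl]-4-diazo-3,4-dihydro-2H-chromene | [N-]=[N+]=C1C[C@@H](c2ccc(OCc3ccccc3)cc2)Oc2cc(OCc3ccccc3)ccc12 | intermediate
14 | 1-{2,4,6-tris(benzyloxy)-3-[(2S)-7-(benzyloxy)-2-[4-(benzyloxy)phenyl]-2H-chromen-4-yl]phenyl}-9-phenylnonan-1-one | O=C(CCCCCCCCc1ccccc1)c1c(OCc2ccccc2)cc(OCc2ccccc2)c(C2=C[C@@H](c3ccc(OCc4ccccc4)cc3)Oc3cc(OCc4ccccc4)ccc23)c1OCc1ccccc1 | intermediate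
15 | 1-{2,4,6-trihydroxy-3-[(2S,4S)-7-hydroxy-2-(4-hydroxyphenyl)-3,4-dihydro-2H-chromen-4-yl]phenyl}-9-phenylnonan-1-one | O=C(CCCCCCCCc1ccccc1)c1c(O)cc(O)c([C@H]2C[C@@H](c3ccc(O)cc3)Oc3cc(O)ccc32)c1O | target

**Count**
Total steps: 7. Longest linear sequence: 5 (steps 3, 4, 5, 6, 7 from phloroglucinol; the flavanone branch is steps 1, 2, 6, 7).

**Three steps most likely to fail**

Step 6 is the riskiest. The bromide in 10 is flanked by two benzyloxy groups, the ketone of 10 is enolisable under hot LiOtBu (α-arylation or aldol side reactions), diazo compound 13 can undergo a 1,2-hydride shift to the unarylated chromene, and hot alkoxide may erode C2 in product 14. The fallback sets out from 5 and comes back at 14, keeping C4 as the carbon nucleophile but without diazo chemistry or hot base. Ketone 5 is condensed with 2,4,6-tri(propan-2-yl)benzenesulfonohydrazide (THF, cat. HCl, rt) to N'-[(2S)-7-(benzyloxy)-2-[4-(benzyloxy)phenyl]-2,3-dihydro-4H-chromen-4-ylidene]-2,4,6-tri(propan-2-yl)benzenesulfonohydrazide F4. A Shapiro reaction (n-BuLi, 2.2 equiv, THF, −78 to 0 °C) gives [(2S)-7-(benzyloxy)-2-[4-(benzyloxy)phenyl]-2H-chromen-4-yl]lithium F5. ZnCl2 at −78 °C converts it into [(2S)-7-(benzyloxy)-2-[4-(benzyloxy)phenyl]-2H-chromen-4-yl]zinc chloride F6, which tolerates the ketone of 10 and is joined to 10 by Negishi coupling (Pd2(dba)3, SPhos, THF, 50 °C) to give 14.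

Step 7 can fail through hydrogenolysis of the allylic, benzylic C2–O bond of the chromene before the shielded alkene is reduced, through slow or unselective alkene reduction, or through ketone over-reduction on prolonged exposure. The fallback sets out from 14 and comes back at 15, separating the two events. Ionic hydrogenation (Et3SiH, CF3CO2H, CH2Cl2, −20 °C) protonates C3 and delivers hydride to the doubly aryl-stabilised C4 cation trans to the C2 aryl, giving 1-{2,4,6-tris(benzyloxy)-3-[(2S,4S)-7-(benzyloxy)-2-[4-(benzyloxy)phenyl]-3,4-dihydro-2H-chromen-4-yl]phenyl}-9-phenylnonan-1-one F7. A short hydrogenolysis (H2, Pd/C, EtOAc–MeOH, rt) on this saturated flavan then gives 15.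

Step 2 can fail because the electron-rich 7-alkoxychromone is a sluggish acceptor, the electron-rich boronic acid may protodeboronate, and the enantioselectivity and its sense must be verified. The fallback sets out from 1 and comes back at 5. Claisen–Schmidt condensation of 1 with 4-(benzyloxy)benzaldehyde (KOH, EtOH, rt) gives (E)-1-[4-(benzyloxy)-2-hydroxyphenyl]-3-[4-(benzyloxy)phenyl]prop-2-en-1-one F1. NaOAc in refluxing EtOH closes it to racemic 7-(benzyloxy)-2-[4-(benzyloxy)phenyl]-2,3-dihydro-4H-chromen-4-one F2. Kinetic resolution by transfer hydrogenation (RuCl(p-cymene)[(R,R)-TsDPEN], HCO2H/Et3N, EtOAc, rt, stopped near 50 % conversion) reduces the 2R enantiomer to (2R,4R)-7-(benzyloxy)-2-[4-(benzyloxy)phenyl]-3,4-dihydro-2H-chromen-4-ol F3, and the unreacted ketone 5 is separated by chromatography.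

**Further compounds**
F1 | step 2 | (E)-1-[4-(benzyloxy)-2-hydroxyphenyl]-3-[4-(benzyloxy)phenyl]prop-2-en-1-one | O=C(/C=C/c1ccc(OCc2ccccc2)cc1)c1ccc(OCc2ccccc2)cc1O
F2 | step 2 | racemic 7-(benzyloxy)-2-[4-(benzyloxy)phenyl]-2,3-dihydro-4H-chromen-4-one | O=C1CC(c2ccc(OCc3ccccc3)cc2)Oc2cc(OCc3ccccc3)ccc12
F3 | step 2 | (2R,4R)-7-(benzyloxy)-2-[4-(benzyloxy)phenyl]-3,4-dihydro-2H-chromen-4-ol | O[C@@H]1C[C@H](c2ccc(OCc3ccccc3)cc2)Oc2cc(OCc3ccccc3)ccc12
F4 | step 6 | N'-[(2S)-7-(benzyloxy)-2-[4-(benzyloxy)phenyl]-2,3-dihydro-4H-chromen-4-ylidene]-2,4,6-tri(propan-2-yl)benzenesulfonohydrazide | CC(C)c1cc(C(C)C)c(S(=O)(=O)NN=C2C[C@@H](c3ccc(OCc4ccccc4)cc3)Oc3cc(OCc4ccccc4)ccc23)c(C(C)C)c1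
F5 | step 6 | [(2S)-7-(benzyloxy)-2-[4-(benzyloxy)phenyl]-2H-chromen-4-yl]lithium | [Li]C1=C[C@@H](c2ccc(OCc3ccccc3)cc2)Oc2cc(OCc3ccccc3)ccc12
F6 | step 6 | [(2S)-7-(benzyloxy)-2-[4-(benzyloxy)phenyl]-2H-chromen-4-yl]zinc chloride | Cl[Zn]C1=C[C@@H](c2ccc(OCc3ccccc3)cc2)Oc2cc(OCc3ccccc3)ccc12
F7 | step 7 | 1-{2,4,6-tris(benzyloxy)-3-[(2S,4S)-7-(benzyloxy)-2-[4-(benzyloxy)phenyl]-3,4-dihydro-2H-chromen-4-yl]phenyl}-9-phenylnonan-1-one | O=C(CCCCCCCCc1ccccc1)c1c(OCc2ccccc2)cc(OCc2ccccc2)c([C@H]2C[C@@H](c3ccc(OCc4ccccc4)cc3)Oc3cc(OCc4ccccc4)ccc32)c1OCc1ccccc1
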